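Ring B (C5, C6, C7, C8, C9, C10; labdane numbering) is closed last, through its C7–C8 bond, by a rhodium–vinylidene cycloisomerisation of a 1,6-enyne. The step exploits the 3-methylenecyclohexene diene C6=C7–C8=C17 of ring B: C6 and C7 are the carbons of an ethynyl group on C5, C8=C17 is a vinyl group on C9, and one redox-neutral isomerisation delivers the ring and both double bonds. The precursor is therefore a monocyclic ring A carrying the ethynyl group at C5 and the complete, vinyl-branched side chain at C10. Its four stereocentres come from an enantioselective Diels–Alder reaction (C4, C5) and an iridium-catalysed enolate allylation (C9, C10).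

Key step: step 12

Remark (assumption): atoms are numbered as in labdanes (target = 4S,5S,9R,10S). The enantiomers of the two chiral catalysts (steps 5 and 9) are written as the accepted facial models assign them; if a sense proves opposite, the mirror-image catalyst is used and nothing else changes.

Step 1
Reactants: 1 methyl but-2-ynoate; 2 but-3-en-1-ylmagnesium bromide
Product: 3 methyl (2E)-3-methylhepta-2,6-dienoate
Conditions: 2, CuBr·SMe2, THF, −78 °C; then 1, −78 °C; MeOH quench at −78 °C, aq NH4Cl
Reagents that add atoms: none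
Why: syn-carbocupration of the ynoate (organocopper conjugate addition) places the butenyl group cis to copper, so low-temperature protonation should give the E-trisubstituted enoate.

Step 2
Reactants: 3 methyl (2E)-3-methylhepta-2,6-dienoate; 4 allyl methyl carbonate
Product: 5 methyl (2E,6E)-8-[(methoxycarbonyl)oxy]-3-methylocta-2,6-dienoate
Conditions: Ru(=CH-C6H4-2-OiPr)(H2IMes)Cl2 (3 mol %), 4 (4 equiv), CH2Cl2, 40 °C
Reagents that add atoms: none
Why: olefin cross-metathesis of the terminal alkene with excess 4; the trisubstituted conjugated alkene is inert and the new alkene should form mainly E (minor Z isomer removed by chromatography).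

Step 3
Reactants: 6 3-(trimethylsilyl)prop-2-ynal; 7 2-(triphenyl-λ5-phosphanylidene)propanal
Product: 8 (2E)-2-methyl-5-(trimethylsilyl)pent-2-en-4-ynal
Conditions: CH2Cl2, rt
Reagents that add atoms: none
Why: Wittig olefination with a stabilised formyl ylide should give the E enal (alkynyl trans to CHO) and stop there, because the α-branched product enal is far less electrophilic than the ynal.

Step 4
Reactants: 9 pent-1-en-3-one
Product: 10 (Z)-triisopropyl(penta-1,3-dien-3-yloxy)silane
Conditions: iPr3SiOTf, Et3N, CH2Cl2, 0 °C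
Reagents that add atoms: triisopropylsilyl trifluoromethanesulfonate, CC(C)[Si](C(C)C)(C(C)C)OS(=O)(=O)C(F)(F)F
Why: soft enolisation and O-silylation of the enone should give the Z 2-silyloxydiene, whose terminal methyl group points outward in the s-cis conformer.

Step 5
Reactants: 8 (2E)-2-methyl-5-(trimethylsilyl)pent-2-en-4-ynal; 10 (Z)-triisopropyl(penta-1,3-dien-3-yloxy)silane
Product: 11 (1S,6S)-1,5-dimethyl-4-[(triisopropylsilyl)oxy]-6-[(trimethylsilyl)ethynyl]cyclohex-3-ene-1-carbaldehyde (mixture of epimers at C-5 of this name)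
Conditions: (R)-o-tolyl-oxazaborolidinium triflimide [from (R)-α,α-diphenylprolinol, o-tolylboroxine, HNTf2] (20 mol %), CH2Cl2, −78 → −40 °C
Reagents that add atoms: none
Why: Lewis-acid-catalysed enantioselective Diels–Alder reaction in which the nucleophilic CH(CH3) terminus of the silyloxydiene bonds to the enal β-carbon (para regiochemistry), the E geometry of 8 fixes CHO trans and CH3 cis to the alkynyl group, and the catalyst directs the diene to the Si face of the enal α-carbon, setting C4 (S) and C5 (S); the methyl-bearing C10 forms as an inconsequential epimer mixture.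

Step 6
Reactants: 11 (1S,6S)-1,5-dimethyl-4-[(triisopropylsilyl)oxy]-6-[(trimethylsilyl)ethynyl]cyclohex-3-ene-1-carbaldehyde
Product: 13 (3S,4S)-4-(hydroxymethyl)-2,4-dimethyl-3-[(trimethylsilyl)ethynyl]cyclohexan-1-one (C-2 epimers), via silyl enol ether alcohol 12 (not isolated)
Conditions: NaBH4, EtOH, 0 °C; acetone; then 1 M HCl, THF, rt
Reagents that add atoms: none
Why: borohydride reduces the aldehyde while the ketone stays masked as the silyl enol ether, and acid hydrolysis of the enol ether then releases the C1 ketone; the epimeric centre C10 is erased in step 8.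

Step 7
Reactants: 13 (3S,4S)-4-(hydroxymethyl)-2,4-dimethyl-3-[(trimethylsilyl)ethynyl]cyclohexan-1-one
Product: 14 [(1S,2S)-1,3-dimethyl-4-oxo-2-[(trimethylsilyl)ethynyl]cyclohexyl]methyl acetate (C-3 epimers)
Conditions: Ac2O, pyridine, DMAP (cat.), CH2Cl2, rt
Reagents that add atoms: acetic anhydride, CC(=O)OC(C)=O
Why: DMAP-catalysed acylation of the neopentyl primary alcohol installs the acetate of the target, which should tolerate the later neutral, buffered or weakly Lewis-acidic conditions.

Step 8
Reactants: 14 [(1S,2S)-1,3-dimethyl-4-oxo-2-[(trimethylsilyl)ethynyl]cyclohexyl]methyl acetate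
Product: 15 [(1S,2R)-1,3-dimethyl-2-[(trimethylsilyl)ethynyl]-4-[(trimethylsilyl)oxy]cyclohex-3-en-1-yl]methyl acetate
Conditions: Me3SiCl, NaI, Et3N, MeCN, rt
Reagents that add atoms: chlorotrimethylsilane, C[Si](C)(C)Cl
Why: thermodynamic silyl enol ether formation (Me3SiI made in situ, amine base) should favour the tetrasubstituted C1=C10 enol ether, which removes the C10 epimers and defines the enolate for step 9.

Step 9
Reactants: 15 [(1S,2R)-1,3-dimethyl-2-[(trimethylsilyl)ethynyl]-4-[(trimethylsilyl)oxy]cyclohex-3-en-1-yl]methyl acetate; 5 methyl (2E,6E)-8-[(methoxycarbonyl)oxy]-3-methylocta-2,6-dienoate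
Product: 16 methyl (2E,6R)-6-[(1S,2R,3S)-3-(acetoxymethyl)-1,3-dimethyl-6-oxo-2-[(trimethylsilyl)ethynyl]cyclohexyl]-3-methylocta-2,7-dienoate
Conditions: [Ir(cod)Cl]2 (2.5 mol %), (Sa,S,S)-binaphthol N,N-bis(1-phenylethyl)phosphoramidite (5 mol %), CsF (0.4 equiv), ZnF2 (0.5 equiv), DME, 50 °C
Reagents that add atoms: none
Why: iridium-catalysed branch-selective allylic alkylation of a fluoride-released ketone enolate, in which the enolate attacks the substituted terminus of the Ir–phosphoramidite π-allyl so that the ligand fixes C9 (R), while the enolate reacts on its face anti to the neighbouring C5 alkynyl group (2,3-trans alkylation) and so fixes the quaternary C10 (S).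

Step 10
Reactants: 16 methyl (2E,6R)-6-[(1S,2R,3S)-3-(acetoxymethyl)-1,3-dimethyl-6-oxo-2-[(trimethylsilyl)ethynyl]cyclohexyl]-3-methylocta-2,7-dienoate
Product: 18 methyl (2E,6R)-6-[(1S,2S,3S)-3-(acetoxymethyl)-1,3-dimethyl-2-[(trimethylsilyl)ethynyl]cyclohexyl]-3-methylocta-2,7-dienoate, via tosylhydrazone 17 (not isolated)
Conditions: TsNHNH2, EtOH, 70 °C; solvent exchange; catecholborane, CHCl3, 0 °C → rt; NaOAc·3H2O, 60 °C
Reagents that add atoms: 4-methylbenzenesulfonohydrazide, Cc1ccc(cc1)S(=O)(=O)NN (its atoms stay only in intermediate 17)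
Why: reductive deoxygenation through the tosylhydrazone (hydride addition to C=N, then loss of sulfinate and N2 from the diazene) turns C1=O into CH2 without touching the esters, alkenes or silylalkyne; C1 is not stereogenic.

Step 11
Reactants: 18 methyl (2E,6R)-6-[(1S,2S,3S)-3-(acetoxymethyl)-1,3-dimethyl-2-[(trimethylsilyl)ethynyl]cyclohexyl]-3-methylocta-2,7-dienoate
Product: 19 methyl (2E,6R)-6-[(1S,2S,3S)-3-(acetoxymethyl)-2-ethynyl-1,3-dimethylcyclohexyl]-3-methylocta-2,7-dienoate
Conditions: Bu4NF, AcOH (1:1), THF, 0 °C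
Reagents that add atoms: none
Why: fluoride-mediated protodesilylation of the alkynylsilane, buffered with acetic acid so that the acetate and methyl ester survive.

Step 12
Reactants: 19 methyl (2E,6R)-6-[(1S,2S,3S)-3-(acetoxymethyl)-2-ethynyl-1,3-dimethylcyclohexyl]-3-methylocta-2,7-dienoate
Product: 20 methyl (2E)-5-[(1R,4aS,5S,8aS)-5-(acetoxymethyl)-5,8a-dimethyl-2-methylidene-1,2,4a,5,6,7,8,8a-octahydronaphthalen-1-yl]-3-methylpent-2-enoate (CNP0148290.1)
Conditions: [Rh(cod)Cl]2 (5 mol %), P(4-FC6H4)3 (20 mol %), DMF, 85 °C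
Reagents that add atoms: none
Why: Rh(I) converts the terminal alkyne into a rhodium vinylidene (1,2-hydrogen shift) whose Rh=C7 bond adds [2+2] to the C8=C17 vinyl group, forming C7–C8 in a rhodacyclobutane; β-hydride elimination of H-8 and C–H reductive elimination at C7 then release the C6=C7–C8=C17 diene and Rh(I). The closest known reaction is the Rh(I)/triarylphosphine cycloisomerisation of carbon-tethered 1,6-enynes to 3-methylenecyclohexenes through vinylidene intermediates. Ring B closes in a formal 6-endo mode, both alkyne carbons (C6, C7) entering the ring together with C5 and C10 of ring A, C9 and C8. No stereocentre is created (C8 becomes sp2); C5, C9 and C10 are already set, and the equatorial ethynyl and C9 arms on neighbouring ring-A carbons enforce the trans ring fusion. The step needs six-ring (vinylidene) selectivity over five-ring Alder-ene or metathesis-type closure and chemoselectivity for the monosubstituted alkene, which the terminal alkyne, the neutral Rh–phosphine/DMF system and the remote, trisubstituted, electron-poor enoate should secure.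

Compound list
1 | methyl but-2-ynoate | CC#CC(=O)OC | starting material
2 | but-3-en-1-ylmagnesium bromide | C=CCC[Mg]Br | starting material
3 | methyl (2E)-3-methylhepta-2,6-dienoate | C=CCC/C(C)=C/C(=O)OC | intermediate
4 | allyl methyl carbonate | C=CCOC(=O)OC | starting material
5 | methyl (2E,6E)-8-[(methoxycarbonyl)oxy]-3-methylocta-2,6-dienoate | COC(=O)OC/C=C/CC/C(C)=C/C(=O)OC | intermediate
6 | 3-(trimethylsilyl)prop-2-ynal | C[Si](C)(C)C#CC=O | starting material
7 | 2-(triphenyl-λ5-phosphanylidene)propanal | CC(C=O)=P(c1ccccc1)(c1ccccc1)c1ccccc1 | starting material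
8 | (2E)-2-methyl-5-(trimethylsilyl)pent-2-en-4-ynal | O=C/C(C)=C/C#C[Si](C)(C)C | intermediate
9 | pent-1-en-3-one | CCC(=O)C=C | starting material
10 | (Z)-triisopropyl(penta-1,3-dien-3-yloxy)silane | C/C=C(\O[Si](C(C)C)(C(C)C)C(C)C)C=C | intermediate
11 | (1S,6S)-1,5-dimethyl-4-[(triisopropylsilyl)oxy]-6-[(trimethylsilyl)ethynyl]cyclohex-3-ene-1-carbaldehyde, CHO trans to the alkynyl group, C-5 epimers | O=C[C@@]1(C)CC=C(O[Si](C(C)C)(C(C)C)C(C)C)C(C)[C@@H]1C#C[Si](C)(C)C | intermediate
12 | [(1S,6S)-1,5-dimethyl-4-[(triisopropylsilyl)oxy]-6-[(trimethylsilyl)ethynyl]cyclohex-3-en-1-yl]methanol, C-5 epimers | OC[C@@]1(C)CC=C(O[Si](C(C)C)(C(C)C)C(C)C)C(C)[C@@H]1C#C[Si](C)(C)C | intermediate (not isolated)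
13 | (3S,4S)-4-(hydroxymethyl)-2,4-dimethyl-3-[(trimethylsilyl)ethynyl]cyclohexan-1-one, C-2 epimers | OC[C@@]1(C)CCC(=O)C(C)[C@@H]1C#C[Si](C)(C)C | intermediate
14 | [(1S,2S)-1,3-dimethyl-4-oxo-2-[(trimethylsilyl)ethynyl]cyclohexyl]methyl acetate, C-3 epimers | CC(=O)OC[C@@]1(C)CCC(=O)C(C)[C@@H]1C#C[Si](C)(C)C | intermediate
15 | [(1S,2R)-1,3-dimethyl-2-[(trimethylsilyl)ethynyl]-4-[(trimethylsilyl)oxy]cyclohex-3-en-1-yl]methyl acetate | CC(=O)OC[C@@]1(C)CCC(O[Si](C)(C)C)=C(C)[C@@H]1C#C[Si](C)(C)C | intermediate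
16 | methyl (2E,6R)-6-[(1S,2R,3S)-3-(acetoxymethyl)-1,3-dimethyl-6-oxo-2-[(trimethylsilyl)ethynyl]cyclohexyl]-3-methylocta-2,7-dienoate | CC(=O)OC[C@@]1(C)CCC(=O)[C@@](C)([C@@H](C=C)CC/C(C)=C/C(=O)OC)[C@@H]1C#C[Si](C)(C)C | intermediate
17 | 4-methylbenzenesulfonylhydrazone of 16 (at the ring ketone) | CC(=O)OC[C@@]1(C)CCC(=NNS(=O)(=O)c2ccc(C)cc2)[C@@](C)([C@@H](C=C)CC/C(C)=C/C(=O)OC)[C@@H]1C#C[Si](C)(C)C | intermediate (not isolated)
18 | methyl (2E,6R)-6-[(1S,2S,3S)-3-(acetoxymethyl)-1,3-dimethyl-2-[(trimethylsilyl)ethynyl]cyclohexyl]-3-methylocta-2,7-dienoate | CC(=O)OC[C@@]1(C)CCC[C@@](C)([C@@H](C=C)CC/C(C)=C/C(=O)OC)[C@@H]1C#C[Si](C)(C)C | intermediate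
19 | methyl (2E,6R)-6-[(1S,2S,3S)-3-(acetoxymethyl)-2-ethynyl-1,3-dimethylcyclohexyl]-3-methylocta-2,7-dienoate | CC(=O)OC[C@@]1(C)CCC[C@@](C)([C@@H](C=C)CC/C(C)=C/C(=O)OC)[C@@H]1C#C | intermediate
20 | methyl (2E)-5-[(1R,4aS,5S,8aS)-5-(acetoxymethyl)-5,8a-dimethyl-2-methylidene-1,2,4a,5,6,7,8,8a-octahydronaphthalen-1-yl]-3-methylpent-2-enoate | C=C1C=C[C@@H]2[C@@](C)(COC(C)=O)CCC[C@@]2(C)[C@@H]1CC/C(C)=C/C(=O)OC | target

Total step count: 12. Longest linear sequence: 9 steps (steps 3, 5, 6, 7, 8, 9, 10, 11, 12, from 6).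

Steps most likely to fail

1. Step 12 (key step). The vinylidene [2+2] may be slow for an alkyne flanked by two quaternary carbons, so that alkyne oligomerisation, five-ring Alder-ene closure or Rh–H migration of the exocyclic diene into the ring takes over. The fallback sets out from 19 and comes back at 20 through a Heck ring closure. ZrCl4-catalysed anti-hydrostannation of the terminal alkyne (Bu3SnH, toluene, 0 °C) should give methyl (2E,6R)-6-[(1S,2S,3S)-3-(acetoxymethyl)-1,3-dimethyl-2-[(Z)-2-(tributylstannyl)ethenyl]cyclohexyl]-3-methylocta-2,7-dienoate F1. Iododestannylation (I2, CH2Cl2, 0 °C) gives the (Z)-vinyl iodide F2. A 6-exo-trig Heck cyclisation (Pd(OAc)2, PPh3, Ag2CO3, MeCN, 70 °C) onto the C8=C17 vinyl group, with β-hydride elimination of H-8, then forms C7–C8 and the exocyclic methylene of 20.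

2. Step 9. The allyl complex may be attacked at its unsubstituted terminus, the minor less-substituted enol ether may carry the allylation to C2, facial control at the hindered C10 may be poor, or fluoride may strip the alkynylsilane. The fallback sets out from 14 (and 3) and comes back at 16 through a thermal Claisen rearrangement, which also bypasses step 8. Z-selective cross-metathesis of 3 with (Z)-but-2-ene-1,4-diol (cyclometallated Ru–NHC catalyst) gives methyl (2E,6Z)-8-hydroxy-3-methylocta-2,6-dienoate F3. Ketone 14 is converted (HC(OMe)3, TsOH, MeOH) into its dimethyl ketal F4. F4 is heated with F3 and catalytic propionic acid in xylene at 140 °C with removal of methanol, which forms the tetrasubstituted allyl enol ether F5 (not isolated). F5 rearranges through a chair transition state on the face anti to the alkynyl group; with the Z allyl unit this should give the 9R,10S ketone 16.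

3. Step 5. The trisubstituted enynal may add slowly, the diene may be lost to Mukaiyama–Michael addition or protodesilylation, or enantiofacial control may be insufficient. The fallback sets out from 8 and 10 and comes back at 14 through a racemic cycloaddition and resolution. Me2AlCl-promoted Diels–Alder reaction (CH2Cl2, −78 °C) gives the racemic adduct F6, whose relative configuration is still fixed by the E dienophile. Reduction and hydrolysis as in step 6 give the racemic hydroxy ketone F8 via the racemic silyl enol ether alcohol F7 (not isolated). Lipase-catalysed acylation (Burkholderia cepacia lipase, vinyl acetate, MTBE, 30 °C) resolves F8: the required enantiomer is collected as acetate 14, or as unreacted alcohol 13 (then step 7) if it is the slower-reacting one.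

Further compounds
F1 | step 12 | methyl (2E,6R)-6-[(1S,2S,3S)-3-(acetoxymethyl)-1,3-dimethyl-2-[(Z)-2-(tributylstannyl)ethenyl]cyclohexyl]-3-methylocta-2,7-dienoate | CC(=O)OC[C@@]1(C)CCC[C@@](C)([C@@H](C=C)CC/C(C)=C/C(=O)OC)[C@@H]1/C=C\[Sn](CCCC)(CCCC)CCCC
F2 | step 12 | methyl (2E,6R)-6-[(1S,2S,3S)-3-(acetoxymethyl)-2-[(Z)-2-iodoethenyl]-1,3-dimethylcyclohexyl]-3-methylocta-2,7-dienoate | CC(=O)OC[C@@]1(C)CCC[C@@](C)([C@@H](C=C)CC/C(C)=C/C(=O)OC)[C@@H]1/C=C\I
F3 | step 9 | methyl (2E,6Z)-8-hydroxy-3-methylocta-2,6-dienoate | OC/C=C\CC/C(C)=C/C(=O)OC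
F4 | step 9 | [(1S,2S)-4,4-dimethoxy-1,3-dimethyl-2-[(trimethylsilyl)ethynyl]cyclohexyl]methyl acetate | CC(=O)OC[C@@]1(C)CCC(OC)(OC)C(C)[C@@H]1C#C[Si](C)(C)C
F5 | step 9 | methyl (2E,6Z)-8-{[(3R,4S)-4-(acetoxymethyl)-2,4-dimethyl-3-[(trimethylsilyl)ethynyl]cyclohex-1-en-1-yl]oxy}-3-methylocta-2,6-dienoate | CC(=O)OC[C@@]1(C)CCC(OC/C=C\CC/C(C)=C/C(=O)OC)=C(C)[C@@H]1C#C[Si](C)(C)C
F6 | step 5 | racemic 11, rac-(1S*,6S*)-1,5-dimethyl-4-[(triisopropylsilyl)oxy]-6-[(trimethylsilyl)ethynyl]cyclohex-3-ene-1-carbaldehyde (relative configuration shown) | O=C[C@@]1(C)CC=C(O[Si](C(C)C)(C(C)C)C(C)C)C(C)[C@@H]1C#C[Si](C)(C)C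
F7 | step 5 | racemic 12, rac-[(1S*,6S*)-1,5-dimethyl-4-[(triisopropylsilyl)oxy]-6-[(trimethylsilyl)ethynyl]cyclohex-3-en-1-yl]methanol (relative configuration shown) | OC[C@@]1(C)CC=C(O[Si](C(C)C)(C(C)C)C(C)C)C(C)[C@@H]1C#C[Si](C)(C)C
F8 | step 5 | racemic 13, rac-(3S*,4S*)-4-(hydroxymethyl)-2,4-dimethyl-3-[(trimethylsilyl)ethynyl]cyclohexan-1-one (relative configuration shown) | OC[C@@]1(C)CCC(=O)C(C)[C@@H]1C#C[Si](C)(C)C
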